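**Retrosynthetic overview**

1. The last bond broken is the aryl O–S bond of 27, the isovanillyl O-tosylate of the target; the tosyl group is the temporary ring-deactivating group of arm A.
2. Key disconnection: both saturated rings of 27 open to the open-chain biaryl bis-tetraol 24. Forward, one acid treatment closes the tetrahydrofuran of arm A (O9'→C7) and, in arm B, bonds C7 to C1' to give a spiro[4.5]decadienone whose cyclopentane (C7–C8–C8'–C7'–C1') expands by 1,2-shift of C7 from C1' to C6' into the six-membered carbocycle of the tetralin.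
3. Enabling feature: the free hydroxyl on C4' of the guaiacyl ring of arm B is para to C1' (the carbon bearing the C7' methylene), so C1' is the most nucleophilic ring carbon and a neutral dienone can form; C7 is a p-hydroxybenzylic carbinol that ionizes readily. The 3-tosyloxy-4-methoxyphenyl ring of arm A has neither property and stops at the ether.
4. 24 comes from Suzuki union of two aryl bromide tetraols (18, 21), each from a lactone-dianion aldol of aldehyde 15 with an (S)-β-benzyl-β-hydroxy-γ-butyrolactone (8 or 13) followed by LiBH4 reduction; both lactones derive from one Sharpless epoxide (4) and an aryl Grignard reagent.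
5. Ring order: two temporary γ-lactones (steps 3 and 5, opened in steps 8 and 10) → biaryl bond (step 11) → tetrahydrofuran ring and tetralin ring together (step 13).

Key step: step 13

Remark (numbering and assumption): each arm uses lignan numbering (C7 = benzylic carbon on the biaryl ring, C8/C9 and C8'/C9' = chain carbons, C7' = benzylic CH2, C1'–C6' = benzyl ring); C7 is carried as an epimer mixture in 17–24 and drawn without a descriptor, because step 13 ionizes and resets it in both arms.

**Route**

Step 1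
Reactants: 1 itaconic acid 4-methyl ester
Product: 3 methyl 3-(hydroxymethyl)but-3-enoate, via mixed anhydride 2 (not isolated)
Conditions: iBuOCOCl, N-methylmorpholine, THF, −15 °C; then NaBH4, H2O/THF, −15 → 0 °C; used directly
Reagents that add atoms: none
Why: Chemoselective borohydride reduction of a carboxylic acid through its mixed carbonic anhydride (1,2-reduction) should leave the unactivated methyl ester and the alkene untouched.

Step 2
Reactants: 3 methyl 3-(hydroxymethyl)but-3-enoate
Product: 4 methyl 2-[(2S)-2-(hydroxymethyl)oxiran-2-yl]acetate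
Conditions: Ti(OiPr)4 (cat.), L-(+)-diethyl tartrate (cat.), tBuOOH, 4 Å MS, CH2Cl2, −20 °C
Reagents that add atoms: tert-butyl hydroperoxide CC(C)(C)OO
Why: Sharpless asymmetric epoxidation of a 2-substituted allylic alcohol; L-(+)-tartrate should deliver oxygen in the sense that turns allyl alcohol into (S)-glycidol, giving the (S)-epoxide that becomes the C8' carbinol centre of both arms.

Step 3
Reactants: 4 methyl 2-[(2S)-2-(hydroxymethyl)oxiran-2-yl]acetate; 5 1-(benzyloxy)-4-bromo-2-methoxybenzene
Product: 8 (4S)-4-[4-(benzyloxy)-3-methoxybenzyl]-4-hydroxyoxolan-2-one, via arylmagnesium bromide 6 (not isolated), via dihydroxy ester 7 (not isolated)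
Conditions: 5, Mg, THF, rt; 4, iPrMgCl (1 equiv), THF, −40 °C, then 6, CuI (cat.), −40 → −10 °C; NH4Cl (aq); PPTS (cat.), CH2Cl2, rt
Reagents that add atoms: none
Why: Copper-catalysed Grignard opening of a 2,2-disubstituted terminal epoxide at its CH2 terminus leaves the quaternary C–O bond (C8') untouched (a Payne shift of the alkoxide is degenerate), and the primary hydroxyl then closes the γ-lactone onto the methyl ester.

Step 4
Reactants: 9 5-bromo-2-methoxyphenol
Product: 10 5-bromo-2-methoxyphenyl 4-methylbenzenesulfonate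
Conditions: TsCl, Et3N, DMAP (cat.), CH2Cl2, 0 °C → rt
Reagents that add atoms: 4-methylbenzenesulfonyl chloride Cc1ccc(cc1)S(Cl)(=O)=O
Why: Sulfonylation of a phenol installs the group that later deactivates the benzyl ring of arm A towards Friedel–Crafts alkylation.

Step 5
Reactants: 4 methyl 2-[(2S)-2-(hydroxymethyl)oxiran-2-yl]acetate; 10 5-bromo-2-methoxyphenyl 4-methylbenzenesulfonate
Product: 13 (4S)-4-hydroxy-4-[4-methoxy-3-(tosyloxy)benzyl]oxolan-2-one, via arylmagnesium bromide 11 (not isolated), via dihydroxy ester 12 (not isolated)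
Conditions: 10, Mg, LiCl, THF, 0 °C → rt; 4, iPrMgCl (1 equiv), THF, −40 °C, then 11, CuI (cat.), −40 → −10 °C; NH4Cl (aq); PPTS (cat.), CH2Cl2, rt
Reagents that add atoms: none
Why: LiCl-assisted magnesium insertion should tolerate the meta-sulfonate at or below room temperature, and the copper-catalysed epoxide opening and γ-lactonization then proceed as in step 3 with retention at C8'.

Step 6
Reactants: 14 5-bromovanillin
Product: 15 4-(benzyloxy)-3-bromo-5-methoxybenzaldehyde
Conditions: BnBr, K2CO3, DMF, rt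
Reagents that add atoms: benzyl bromide BrCc1ccccc1
Why: Williamson ether synthesis masks the phenol so that the aldehyde stays electrophilic in the aldol step.

Step 7
Reactants: 8 (4S)-4-[4-(benzyloxy)-3-methoxybenzyl]-4-hydroxyoxolan-2-one; 15 4-(benzyloxy)-3-bromo-5-methoxybenzaldehyde
Product: 17 (3R,4S)-4-[4-(benzyloxy)-3-methoxybenzyl]-3-{[4-(benzyloxy)-3-bromo-5-methoxyphenyl](hydroxy)methyl}-4-hydroxyoxolan-2-one (carbinol epimers), via dilithium enolate 16 (not isolated)
Conditions: LiN(iPr)2 (2.2 equiv), THF, −78 °C; then 15, −78 °C; NH4Cl (aq)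
Reagents that add atoms: none
Why: Aldol addition of a β-alkoxide lactone enolate dianion (Fráter–Seebach-type); the aldehyde, bound by the lithium alkoxide on C8', should enter the enolate face cis to that oxygen and trans to the benzyl group, setting C8 (3R).

Step 8
Reactants: 17 aldol lactone of arm B
Product: 18 (2S,3R)-2-[4-(benzyloxy)-3-methoxybenzyl]-3-{[4-(benzyloxy)-3-bromo-5-methoxyphenyl](hydroxy)methyl}butane-1,2,4-triol
Conditions: LiBH4, THF, 0 °C → rt; NH4Cl (aq)
Reagents that add atoms: none
Why: Borohydride reduction of a γ-lactone to the 1,4-diol leaves the aryl bromide and benzyl ethers untouched and removes the base-labile aldol lactone before the cross-coupling.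

Step 9
Reactants: 13 (4S)-4-hydroxy-4-[4-methoxy-3-(tosyloxy)benzyl]oxolan-2-one; 15 4-(benzyloxy)-3-bromo-5-methoxybenzaldehyde
Product: 20 (3R,4S)-3-{[4-(benzyloxy)-3-bromo-5-methoxyphenyl](hydroxy)methyl}-4-hydroxy-4-[4-methoxy-3-(tosyloxy)benzyl]oxolan-2-one (carbinol epimers), via dilithium enolate 19 (not isolated)
Conditions: LiN(iPr)2 (2.2 equiv), THF, −78 °C; then 15, −78 °C; NH4Cl (aq)
Reagents that add atoms: none
Why: The same dianion aldol addition as in step 7 should set C8 cis to the C8' oxygen; the aryl tosylate has no acidic α-hydrogen and should be inert at −78 °C.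

Step 10
Reactants: 20 aldol lactone of arm A
Product: 21 (2S,3R)-3-{[4-(benzyloxy)-3-bromo-5-methoxyphenyl](hydroxy)methyl}-2-[4-methoxy-3-(tosyloxy)benzyl]butane-1,2,4-triol
Conditions: LiBH4, THF, 0 °C → rt; NH4Cl (aq)
Reagents that add atoms: none
Why: Borohydride reduction of the lactone to the diol; LiBH4 does not cleave aryl sulfonates or aryl bromides.

Step 11
Reactants: 18 tetraol bromide of arm B; 21 tetraol bromide of arm A
Product: 23 biaryl bis-tetraol tris(benzyl ether) tosylate, via pinacol boronate 22 (not isolated)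
Conditions: 18, B2pin2, Pd(dppf)Cl2 (cat.), KOAc, 1,4-dioxane, 90 °C; then 21, K3PO4 (aq), 90 °C
Reagents that add atoms: none
Why: One-pot Miyaura borylation and Suzuki–Miyaura cross-coupling joins the two ortho-alkoxy aryl bromides as the hetero-dimer because only one partner is borylated; free hydroxyls and the aryl tosylate are tolerated by the dppf catalyst.

Step 12
Reactants: 23 biaryl bis-tetraol tris(benzyl ether) tosylate
Product: 24 biaryl bis-tetraol triphenol tosylate
Conditions: H2 (1 atm), palladium on carbon (Pd/C), EtOAc/EtOH, rt, short contact time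
Reagents that add atoms: none
Why: Hydrogenolysis of the three phenolic benzyl ethers, which cleave faster than the benzylic carbinol C–O bonds (as in lignin-model syntheses) and leave the aryl sulfonate intact, frees the para-phenols that the key step needs.

Step 13
Reactants: 24 biaryl bis-tetraol triphenol tosylate
Product: 27 target O-tosylate, via bis-tetrahydrofuran 25 (not isolated), via spirodienone 26 (not isolated)
Conditions: (+)-camphor-10-sulfonic acid (0.5 equiv), (CF3)2CHOH/CH2Cl2 (1:4), 4 Å MS, 0 °C → rt, 1 mM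
Reagents that add atoms: none
Why: Acid ionizes both p-hydroxybenzylic carbinols (C7 of each arm) to quinone-methide-type cations that are first trapped by the C9' hydroxyls as the bis-ether 25; in arm B this closure is reversible and the cation is drained by ipso attack of C1' (para to the free C4' hydroxyl) to give spirodienone 26, whose cyclopentane ring (C7–C8–C8'–C7'–C1') expands by dienone–phenol 1,2-shift of C7 from C1' to C6' and rearomatizes to the tetralin. The closest known reaction types are the acid-induced isomerization of olivil-type 7,9'-epoxylignans to cycloolivil-type aryltetralins and the dienone–phenol rearrangement of spiro[4.5]decadienones. Modes of closure: the tetrahydrofuran by 5-membered oxa-cyclization onto a benzylic cation, the cyclopentane by dearomatizing ipso Friedel–Crafts spirocyclization, and the tetralin ring by one-carbon ring expansion of that cyclopentane. C7 of arm A should be set trans to the C8 hydroxymethyl group under reversible closure, and C1 of the tetralin trans to the C2 hydroxymethyl group because the aryl group takes the pseudo-equatorial position; the C8/C8' centres fixed in steps 2, 7 and 9 control both. The step needs arm A to stop at the ether while arm B goes on: the 3-tosyloxy-4-methoxyphenyl ring has no oxygen-stabilized σ-complex at C6' and cannot form a neutral dienone, and sieves exclude the water that could hydrolyse its ipso adduct. It also needs migration of the cation-stabilized C7 (not C7') to the unhindered C6' (para to OMe, not the methoxy-flanked C2') and intramolecular over intermolecular trapping, which high dilution should secure.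

Step 14
Reactants: 27 target O-tosylate
Product: 28 CNP0252244.1
Conditions: Mg turnings, MeOH, rt, ultrasound; NH4Cl (aq)
Reagents that add atoms: none
Why: Reductive S–O cleavage of an aryl tosylate by magnesium in methanol (single-electron transfer) needs neither acid nor heat, so the acid-labile 2-aryltetrahydrofuran of arm A should survive.

**Compound list**

1 | itaconic acid 4-methyl ester (2-methylidenebutanedioic acid 4-methyl ester) | C=C(CC(=O)OC)C(=O)O | starting material
2 | isobutyl carbonic mixed anhydride of 1 | C=C(CC(=O)OC)C(=O)OC(=O)OCC(C)C | intermediate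
3 | methyl 3-(hydroxymethyl)but-3-enoate | C=C(CO)CC(=O)OC | intermediate
4 | methyl 2-[(2S)-2-(hydroxymethyl)oxiran-2-yl]acetate | COC(=O)C[C@]1(CO)CO1 | intermediate
5 | 1-(benzyloxy)-4-bromo-2-methoxybenzene | COc1cc(Br)ccc1OCc1ccccc1 | starting material
6 | [4-(benzyloxy)-3-methoxyphenyl]magnesium bromide | COc1cc([Mg]Br)ccc1OCc1ccccc1 | intermediate
7 | methyl (3S)-3-[4-(benzyloxy)-3-methoxybenzyl]-3,4-dihydroxybutanoate | COC(=O)C[C@](O)(CO)Cc1ccc(OCc2ccccc2)c(OC)c1 | intermediate
8 | (4S)-4-[4-(benzyloxy)-3-methoxybenzyl]-4-hydroxyoxolan-2-one | O=C1C[C@@](O)(Cc2ccc(OCc3ccccc3)c(OC)c2)CO1 | intermediate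
9 | 5-bromo-2-methoxyphenol | COc1ccc(Br)cc1O | starting material
10 | 5-bromo-2-methoxyphenyl 4-methylbenzenesulfonate | COc1ccc(Br)cc1OS(=O)(=O)c1ccc(C)cc1 | intermediate
11 | [4-methoxy-3-(tosyloxy)phenyl]magnesium bromide | COc1ccc([Mg]Br)cc1OS(=O)(=O)c1ccc(C)cc1 | intermediate
12 | methyl (3S)-3,4-dihydroxy-3-[4-methoxy-3-(tosyloxy)benzyl]butanoate | COC(=O)C[C@](O)(CO)Cc1ccc(OC)c(OS(=O)(=O)c2ccc(C)cc2)c1 | intermediate
13 | (4S)-4-hydroxy-4-[4-methoxy-3-(tosyloxy)benzyl]oxolan-2-one | O=C1C[C@@](O)(Cc2ccc(OC)c(OS(=O)(=O)c3ccc(C)cc3)c2)CO1 | intermediate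
14 | 5-bromovanillin (3-bromo-4-hydroxy-5-methoxybenzaldehyde) | COc1cc(C=O)cc(Br)c1O | starting material
15 | 4-(benzyloxy)-3-bromo-5-methoxybenzaldehyde | COc1cc(C=O)cc(Br)c1OCc1ccccc1 | intermediate
16 | dilithium enolate-alkoxide of 8 | [Li+].[Li+].[O-]C1=C[C@@]([O-])(Cc2ccc(OCc3ccccc3)c(OC)c2)CO1 | intermediate
17 | (3R,4S)-4-[4-(benzyloxy)-3-methoxybenzyl]-3-{[4-(benzyloxy)-3-bromo-5-methoxyphenyl](hydroxy)methyl}-4-hydroxyoxolan-2-one, carbinol epimers | O=C1OC[C@](O)(Cc2ccc(OCc3ccccc3)c(OC)c2)[C@H]1C(O)c1cc(OC)c(OCc2ccccc2)c(Br)c1 | intermediate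
18 | (2S,3R)-2-[4-(benzyloxy)-3-methoxybenzyl]-3-{[4-(benzyloxy)-3-bromo-5-methoxyphenyl](hydroxy)methyl}butane-1,2,4-triol, carbinol epimers | COc1cc(C[C@@](O)(CO)[C@H](CO)C(O)c2cc(OC)c(OCc3ccccc3)c(Br)c2)ccc1OCc1ccccc1 | intermediate
19 | dilithium enolate-alkoxide of 13 | [Li+].[Li+].[O-]C1=C[C@@]([O-])(Cc2ccc(OC)c(OS(=O)(=O)c3ccc(C)cc3)c2)CO1 | intermediate
20 | (3R,4S)-3-{[4-(benzyloxy)-3-bromo-5-methoxyphenyl](hydroxy)methyl}-4-hydroxy-4-[4-methoxy-3-(tosyloxy)benzyl]oxolan-2-one, carbinol epimers | O=C1OC[C@](O)(Cc2ccc(OC)c(OS(=O)(=O)c3ccc(C)cc3)c2)[C@H]1C(O)c1cc(OC)c(OCc2ccccc2)c(Br)c1 | intermediate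
21 | (2S,3R)-3-{[4-(benzyloxy)-3-bromo-5-methoxyphenyl](hydroxy)methyl}-2-[4-methoxy-3-(tosyloxy)benzyl]butane-1,2,4-triol, carbinol epimers | COc1ccc(C[C@@](O)(CO)[C@H](CO)C(O)c2cc(OC)c(OCc3ccccc3)c(Br)c2)cc1OS(=O)(=O)c1ccc(C)cc1 | intermediate
22 | pinacol boronate of 18 (Bpin in place of Br) | COc1cc(C[C@@](O)(CO)[C@H](CO)C(O)c2cc(OC)c(OCc3ccccc3)c(B3OC(C)(C)C(C)(C)O3)c2)ccc1OCc1ccccc1 | intermediate
23 | biaryl bis-tetraol tris(benzyl ether) tosylate: 5,5'-linked biphenyl, each ring 4-benzyloxy-3-methoxy, ring A carrying at C1 the chain CH(OH)–(3R)-CH(CH2OH)–(2S)-C(OH)(CH2OH)–CH2–[4-methoxy-3-(tosyloxy)phenyl] (arm A), ring B the same chain ending in CH2–[4-(benzyloxy)-3-methoxyphenyl] (arm B) | COc1ccc(C[C@@](O)(CO)[C@H](CO)C(O)c2cc(OC)c(OCc3ccccc3)c(-c3cc(C(O)[C@@H](CO)[C@](O)(CO)Cc4ccc(OCc5ccccc5)c(OC)c4)cc(OC)c3OCc3ccccc3)c2)cc1OS(=O)(=O)c1ccc(C)cc1 | intermediate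
24 | biaryl bis-tetraol triphenol tosylate: 23 with the three benzyl ethers replaced by free phenols (arm B ends in 4-hydroxy-3-methoxybenzyl) | COc1ccc(C[C@@](O)(CO)[C@H](CO)C(O)c2cc(OC)c(O)c(-c3cc(C(O)[C@@H](CO)[C@](O)(CO)Cc4ccc(O)c(OC)c4)cc(OC)c3O)c2)cc1OS(=O)(=O)c1ccc(C)cc1 | intermediate
25 | bis-tetrahydrofuran: both arms closed as (2S,3R,4S)-2-aryl-4-benzyl-4-hydroxy-3-(hydroxymethyl)oxolanes | COc1ccc(C[C@@]2(O)CO[C@H](c3cc(OC)c(O)c(-c4cc([C@H]5OC[C@](O)(Cc6ccc(O)c(OC)c6)[C@@H]5CO)cc(OC)c4O)c3)[C@H]2CO)cc1OS(=O)(=O)c1ccc(C)cc1 | intermediate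
26 | spirodienone: arm A as in 25; arm B a 7-methoxyspiro[4.5]deca-6,9-dien-8-one whose cyclopentane carries the biaryl ring at C7 (trans to the C8 hydroxymethyl), and hydroxyl plus hydroxymethyl at C8'; spiro carbon unassigned | COc1ccc(C[C@@]2(O)CO[C@H](c3cc(OC)c(O)c(-c4cc([C@@H]5[C@@H](CO)[C@](O)(CO)CC56C=CC(=O)C(OC)=C6)cc(OC)c4O)c3)[C@H]2CO)cc1OS(=O)(=O)c1ccc(C)cc1 | intermediate
27 | target O-tosylate: the target with the isovanillyl phenol as its 4-methylbenzenesulfonate | COc1ccc(C[C@@]2(O)CO[C@H](c3cc(OC)c(O)c(-c4cc([C@H]5c6cc(O)c(OC)cc6C[C@@](O)(CO)[C@@H]5CO)cc(OC)c4O)c3)[C@H]2CO)cc1OS(=O)(=O)c1ccc(C)cc1 | intermediate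
28 | CNP0252244.1: 5,5'-biaryl of a (2S,3R,4S)-olivil-type oxolane (isovanillyl at C4) and a (1S,2S,3S)-cycloolivil-type tetralin | COc1ccc(C[C@@]2(O)CO[C@H](c3cc(OC)c(O)c(-c4cc([C@H]5c6cc(O)c(OC)cc6C[C@@](O)(CO)[C@@H]5CO)cc(OC)c4O)c3)[C@H]2CO)cc1O | target

**Totals and risks**

Total step count: 14. Longest linear sequence: 9 steps (1, 2, 3, 7, 8, 11, 12, 13, 14).

Risk 1 (step 13): the two arms may not be told apart. The ether of arm A may re-ionize and alkylate its own ring, arm B may stall at the ether stage, or quinone methides may be trapped intermolecularly. In that case the two rings would be closed one at a time before the biaryl bond is made. Setting out from 18, CF3CO2H in CH2Cl2 at 0 °C would cyclize the benzyl-protected tetraol by Friedel–Crafts alkylation para to the methoxy group to the aryltetralin bromide F1. Setting out from 21, PPTS in CH2Cl2 would close only the ether ring to the 2-aryltetrahydrofuran bromide F2, since the tosyloxy ring cannot alkylate. Miyaura borylation of F1 to the pinacol boronate F3 and Suzuki coupling with F2 under the conditions of step 11 would give the tris(benzyl ether) F4. Hydrogenolysis (H2, palladium on carbon, EtOAc, short contact time) would return to the route at 27.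

Risk 2 (step 7; step 9 shares it): the dianion aldol may add on the enolate face cis to the benzyl group, or revert by retro-aldol on warming. Control would then be moved from the kinetic addition to a thermodynamic one. Setting out from 17 as obtained (mixed at C8), Dess–Martin oxidation of the secondary carbinol would give the β-keto lactone F5. Its doubly activated C8–H should equilibrate (Et3N) to the isomer with the aroyl group trans to the benzyl substituent and hydrogen-bonded to the tertiary hydroxyl. LiBH4 would then reduce ketone and lactone together and rejoin the route at 18.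

Risk 3 (step 5): the sulfonate may not survive the organomagnesium stage, through sulfonyl transfer to the aryl Grignard reagent or sluggish magnesium insertion. The isovanillyl oxygen would then be carried as a benzyl ether through the C–C bond formation and sulfonylated afterwards. Setting out from 4 and commercial 2-(benzyloxy)-4-bromo-1-methoxybenzene, the Grignard reagent F6 (Mg, THF) would open the epoxide under the conditions of step 3 to the dihydroxy ester F7, which lactonizes (PPTS) to the benzyl ether lactone F8. Hydrogenolysis (H2, palladium on carbon) to the phenol lactone F9 and selective sulfonylation of the phenol (TsCl, K2CO3, acetone; the tertiary alcohol is inert) would rejoin the route at 13.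

Further compounds

F1 | step 13 | (1S,2S,3S)-7-(benzyloxy)-1-[4-(benzyloxy)-3-bromo-5-methoxyphenyl]-2,3-bis(hydroxymethyl)-6-methoxy-1,2,3,4-tetrahydronaphthalen-3-ol | COc1cc([C@H]2c3cc(OCc4ccccc4)c(OC)cc3C[C@@](O)(CO)[C@@H]2CO)cc(Br)c1OCc1ccccc1
F2 | step 13 | (2S,3R,4S)-2-[4-(benzyloxy)-3-bromo-5-methoxyphenyl]-3-(hydroxymethyl)-4-[4-methoxy-3-(tosyloxy)benzyl]oxolan-4-ol | COc1ccc(C[C@@]2(O)CO[C@H](c3cc(OC)c(OCc4ccccc4)c(Br)c3)[C@H]2CO)cc1OS(=O)(=O)c1ccc(C)cc1
F3 | step 13 | pinacol boronate of F1 (Bpin in place of Br) | COc1cc([C@H]2c3cc(OCc4ccccc4)c(OC)cc3C[C@@](O)(CO)[C@@H]2CO)cc(B2OC(C)(C)C(C)(C)O2)c1OCc1ccccc1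
F4 | step 13 | tris(benzyl ether) of 27 (both biaryl phenols and the tetralin phenol benzylated) | COc1ccc(C[C@@]2(O)CO[C@H](c3cc(OC)c(OCc4ccccc4)c(-c4cc([C@H]5c6cc(OCc7ccccc7)c(OC)cc6C[C@@](O)(CO)[C@@H]5CO)cc(OC)c4OCc4ccccc4)c3)[C@H]2CO)cc1OS(=O)(=O)c1ccc(C)cc1
F5 | step 7 | (3S,4S)-3-[4-(benzyloxy)-3-bromo-5-methoxybenzoyl]-4-[4-(benzyloxy)-3-methoxybenzyl]-4-hydroxyoxolan-2-one | O=C1OC[C@](O)(Cc2ccc(OCc3ccccc3)c(OC)c2)[C@H]1C(=O)c1cc(OC)c(OCc2ccccc2)c(Br)c1
F6 | step 5 | [3-(benzyloxy)-4-methoxyphenyl]magnesium bromide | COc1ccc([Mg]Br)cc1OCc1ccccc1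
F7 | step 5 | methyl (3S)-3-[3-(benzyloxy)-4-methoxybenzyl]-3,4-dihydroxybutanoate | COC(=O)C[C@](O)(CO)Cc1ccc(OC)c(OCc2ccccc2)c1
F8 | step 5 | (4S)-4-[3-(benzyloxy)-4-methoxybenzyl]-4-hydroxyoxolan-2-one | O=C1C[C@@](O)(Cc2ccc(OC)c(OCc3ccccc3)c2)CO1
F9 | step 5 | (4S)-4-hydroxy-4-(3-hydroxy-4-methoxybenzyl)oxolan-2-one | O=C1C[C@@](O)(Cc2ccc(OC)c(O)c2)CO1
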